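I reckoned both new flasks from the violet run.

| flask | substrate | partner | other conformer | remark | time |
|---|---|---|---|---|---|
| red | 0.30 M | 0.051 M | 0.30 M | run made earlier |  |
| amber | 0.30 M | 0.11 M | 0.30 M | run made earlier |  |
| violet | 0.30 M | 0.22 M | 0.30 M | run made earlier |  |
| teal | 0.30 M | 0.24 M | 0.20 M | run made earlier |  |
| south-east | 0.30 M | 0.0600 M | 0.0800 M |  | 5.0 min |
| south | 0.30 M | 0.240 M | 0.300 M |  | 5.0 min |

- red (time / min: target / %): 0.417: 1.3; 1.33: 3.0; 2.50: 1.7; 4.00: 3.5
- amber (time / min: target / %): 0.250: 0.9; 0.667: 2.0; 1.50: 5.1; 4.00: 8.0
- violet (time / min: target / %): 0.833: 7.9; 2.00: 14.7; 2.50: 14.4; 4.00: 14.2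
- teal (time / min: target / %): 0.250: 3.5; 0.667: 8.4; 1.50: 11.3; 4.00: 20.5

(each reading ± 1 percentage point)

- what was read earlier has a scatter of 1 percentage point, one standard deviation
- in a conversion other conformer counts as not yet reacted

- the flask that ends with the higher amount of target, in percent of the substrate and other conformer together charged, or "neither" when 2 percentage points or less lies between them (south-east / south / neither)
- final target, as a percentage of the substrate and other conformer together charged, in south-east
- final target, as a percentage of the substrate and other conformer together charged, in south

Violet's last readings stood at 14.7%, 14.4% and 14.2%, so I took the last as a plateau. Converted to a concentration and divided by the partner charged, it gave the share, the target formed per partner charged, or yield on partner, the limiting reagent: 38.7%.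

Next came the time. I let target approach its plateau as plateau × (1 − e^(−t/τ)), and violet's first reading gave τ = 1.02 min. I assumed that τ stretches as the charge of substrate and other conformer shrinks, which made it 1.62 min in south-east, longer than in violet. By 5.0 min, on this reckoning, south-east had covered 95.4% of its rise. With a fixed share, south-east came to 5.84% and south to 15.4%.

The weak link was that fixed share, since south-east holds 0.0800 M of other conformer, less than the 0.30 M in violet. Suppose instead that the share followed the charged ratio of other conformer to substrate. Teal should then have read 48.7%, but its last reading gave 42.7%, between the two views, and both figures carry scatter. The ratio view lifted south-east to 10.6%, still 4.8 percentage points behind south, which exceeds the margin. I committed to south, with south-east near 5.84%.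

The forecast also chose south, but its 10% for south-east differed from my figure and sat near the ratio end: it read teal as favouring a share set by the ratio of substrate to other conformer, “though fast interconversion isn't excluded”. For south it gave 16%.

South ended at 17.2% and south-east at 6.72%.

    substrate ⇌ other conformer (K = 1.00, k = 0.0180 s⁻¹)
    substrate + partner ⇌ target (K = 11.0 L mol⁻¹, k = 0.0200 L mol⁻¹ s⁻¹)
    partner + other conformer → isomer of the product (k = 0.0120 L mol⁻¹ s⁻¹)

At the end of south-east, substrate and other conformer stood level, at 44.4% and 44.2% of the two together charged, although 0.30 M and 0.0800 M went in. South-east's result corresponds to a share of 42.6%, against the 38.7% read from violet. For the neighbour of south-east with 0.015 M of partner, the share 38.7% gives 1.46%, and that flask ended with 1.73%.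

The data stem from a simulated flask for substances that don't exist; scatter was added.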